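**Retrosynthetic overview**

1. Target 20 ← 19 by fluoride desilylation ← 18 by cross-metathesis of the C6 allyl group, so the acid-sensitive prenyl group and the free phenols appear only after the acid step.
2. 18 ← acid 16 by intramolecular Friedel–Crafts acylation forming C4–C4a and closing ring C, the only ring built (rings A and B are bought as arenes). The strategy rests on C4a, the ring A carbon ortho to O1 and para to the C7 oxygen, and on C3, which carries two one-carbon arms (C2 and C4) and is thus the centre of a prochiral 2-aryl-1,3-diol.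
3. 16 ← alcohol 14 ← acetate 13 ← Mitsunobu O1–C2 bond between monoacetate 8 and phenol 12, so C3 is fixed before any carbonyl stands next to it.
4. 8 ← diol 7 (lipase desymmetrisation) ← arylmalonate 6 ← aryl bromide 4 + diethyl malonate 5; 4 ← aldehyde 1.
5. 12 ← 4-bromoresorcinol 9 by double silylation, Stille allylation and removal of the less hindered silyl group.

Key step: step 12

Assumption: Burkholderia cepacia lipase is taken to acetylate the pro-S hydroxymethyl group of diol 7, giving (S)-8; sense and level of selectivity have to be confirmed on this substrate (the step 5 fallback offers either sense).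

**Route**

Step 1
Reactants: 1 4-bromo-2,5-dimethoxybenzaldehyde
Product: 3 4-bromo-2,5-dimethoxyphenol, via aryl formate 2 (not isolated)
Conditions: mCPBA, CH2Cl2, 0 °C to rt; then MeOH, HCl (cat.), rt
Reagents that add atoms: mCPBA (3-chloroperbenzoic acid), OOC(=O)c1cccc(Cl)c1
Why: Baeyer–Villiger (Dakin-type) oxidation, in which the electron-rich aryl group with its ortho methoxy migrates in the Criegee intermediate to give formate 2, whose methanolysis unmasks the phenol that becomes the C4' hydroxyl.

Step 2
Reactants: 3 4-bromo-2,5-dimethoxyphenol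
Product: 4 (4-bromo-2,5-dimethoxyphenoxy)triisopropylsilane
Conditions: TIPSCl, imidazole, DMF, rt
Reagents that add atoms: triisopropylsilyl chloride, CC(C)[Si](Cl)(C(C)C)C(C)C
Why: Standard phenol silylation, with triisopropylsilyl chosen over a smaller silyl group because this ether has to pass phosphate base at 80 °C, LiAlH4 and (i-Bu)2AlH before the final fluoride step.

Step 3
Reactants: 4 (4-bromo-2,5-dimethoxyphenoxy)triisopropylsilane; 5 diethyl malonate
Product: 6 diethyl 2-[2,5-dimethoxy-4-(triisopropylsilyloxy)phenyl]malonate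
Conditions: Pd(OAc)2 (cat.), [HP(t-Bu)3]BF4 (cat.), K3PO4, toluene, 80 °C
Reagents that add atoms: none
Why: Palladium-catalysed α-arylation of a malonate (Buchwald–Hartwig-type enolate arylation), in which the bulky electron-rich phosphine allows oxidative addition of the electron-rich ortho-substituted bromide to zerovalent palladium and the product, resting as its hindered enolate, should not arylate twice.

Step 4
Reactants: 6 diethyl 2-[2,5-dimethoxy-4-(triisopropylsilyloxy)phenyl]malonate
Product: 7 2-[2,5-dimethoxy-4-(triisopropylsilyloxy)phenyl]propane-1,3-diol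
Conditions: LiAlH4 (excess), THF, 0 °C to rt (malonate added to the hydride); Fieser work-up
Reagents that add atoms: none
Why: Hydride reduction of both esters to the prochiral 2-aryl-1,3-diol, where adding the malonate to excess cold LiAlH4 keeps reduction ahead of enolate formation at the acidic malonate C–H and the aryl triisopropylsilyl ether is inert to hydride.

Step 5
Reactants: 7 2-[2,5-dimethoxy-4-(triisopropylsilyloxy)phenyl]propane-1,3-diol
Product: 8 (2S)-2-[2,5-dimethoxy-4-(triisopropylsilyloxy)phenyl]-3-hydroxypropyl acetate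
Conditions: Burkholderia cepacia lipase (immobilised), vinyl acetate, t-BuOMe, rt, stopped before diacetate builds up
Reagents that add atoms: vinyl acetate, CC(=O)OC=C
Why: Lipase-catalysed desymmetrisation of a prochiral 2-aryl-1,3-propanediol by irreversible transesterification (vinyl alcohol leaves as acetaldehyde), in which the enzyme acetylates one enantiotopic hydroxymethyl arm and thereby sets the stereocentre that becomes C3, while the slower second acetylation should consume mainly the minor enantiomer and raise the ee of 8.

Step 6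
Reactants: 9 4-bromoresorcinol
Product: 10 1-bromo-2,4-bis(triisopropylsilyloxy)benzene
Conditions: TIPSCl (2.4 equiv), imidazole, DMF, 40 °C
Reagents that add atoms: triisopropylsilyl chloride, CC(C)[Si](Cl)(C(C)C)C(C)C
Why: Double phenol silylation with silyl chloride and imidazole, gentle warming bringing the hindered oxygen next to bromine to completion.

Step 7
Reactants: 10 1-bromo-2,4-bis(triisopropylsilyloxy)benzene
Product: 11 1-allyl-2,4-bis(triisopropylsilyloxy)benzene
Conditions: allylSnBu3, Pd(PPh3)4 (cat.), DMF, 95 °C
Reagents that add atoms: allyltributylstannane, C=CC[Sn](CCCC)(CCCC)CCCC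
Why: Stille coupling of an aryl bromide with an allylstannane, whose neutral fluoride-free conditions leave both aryl silyl ethers intact and place the allyl group at the future C6.

Step 8
Reactants: 11 1-allyl-2,4-bis(triisopropylsilyloxy)benzene
Product: 12 4-allyl-3-(triisopropylsilyloxy)phenol
Conditions: Bu4NF (1.0 equiv), AcOH (1.0 equiv), THF, −20 °C, stopped at partial conversion
Reagents that add atoms: none
Why: Fluoride-induced Si–O cleavage of an aryl silyl ether, selective because the silicon on the C4 oxygen is flanked by two ring hydrogens whereas the one on the C2 oxygen is shielded by the ortho allyl group and the two phenoxide leaving groups are electronically alike, so one equivalent of buffered fluoride should free the oxygen para to allyl first (unreacted 11 can be recycled).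

Step 9
Reactants: 8 (2S)-2-[2,5-dimethoxy-4-(triisopropylsilyloxy)phenyl]-3-hydroxypropyl acetate; 12 4-allyl-3-(triisopropylsilyloxy)phenol
Product: 13 (2S)-3-[4-allyl-3-(triisopropylsilyloxy)phenoxy]-2-[2,5-dimethoxy-4-(triisopropylsilyloxy)phenyl]propyl acetate
Conditions: PPh3, DIAD, toluene, 0 °C to rt
Reagents that add atoms: none
Why: Mitsunobu etherification, in which the free primary hydroxyl of 8 is activated as an alkoxyphosphonium ion and displaced by the phenoxide of 12 at a CH2 that is not the stereocentre, forming O1–C2 while no carbonyl flanks C3 (no β-elimination) and the neutral medium prevents the 1,3-acetyl shift that would racemise 8.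

Step 10
Reactants: 13 (2S)-3-[4-allyl-3-(triisopropylsilyloxy)phenoxy]-2-[2,5-dimethoxy-4-(triisopropylsilyloxy)phenyl]propyl acetate
Product: 14 (2R)-3-[4-allyl-3-(triisopropylsilyloxy)phenoxy]-2-[2,5-dimethoxy-4-(triisopropylsilyloxy)phenyl]propan-1-ol
Conditions: (i-Bu)2AlH (2.5 equiv), CH2Cl2, −78 °C; aqueous potassium sodium tartrate
Reagents that add atoms: none
Why: Reductive cleavage of the acetate with an aluminium hydride, chosen over carbonate in methanol so that the aryl silyl ethers are not put at risk, the terminal alkene being inert to hydroalumination at this temperature (the descriptor changes to R only through the priority rules).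

Step 11
Reactants: 14 (2R)-3-[4-allyl-3-(triisopropylsilyloxy)phenoxy]-2-[2,5-dimethoxy-4-(triisopropylsilyloxy)phenyl]propan-1-ol
Product: 16 (2S)-3-[4-allyl-3-(triisopropylsilyloxy)phenoxy]-2-[2,5-dimethoxy-4-(triisopropylsilyloxy)phenyl]propanoic acid, via aldehyde 15 (not isolated)
Conditions: TEMPO (cat.), PhI(OAc)2 (2.2 equiv), MeCN/H2O, 0 °C to rt
Reagents that add atoms: water, O
Why: Oxoammonium (TEMPO) oxidation with PhI(OAc)2 as terminal oxidant, taking the alcohol through aldehyde 15 and its hydrate to the acid in one flask in a weakly acidic medium in which the α-aryl β-aryloxy aldehyde should neither enolise nor lose phenoxide by E1cB elimination, and without a chlorine oxidant that could halogenate the electron-rich rings.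

Step 12
Reactants: 16 (2S)-3-[4-allyl-3-(triisopropylsilyloxy)phenoxy]-2-[2,5-dimethoxy-4-(triisopropylsilyloxy)phenyl]propanoic acid
Product: 18 (3S)-6-allyl-3-[2,5-dimethoxy-4-(triisopropylsilyloxy)phenyl]-7-(triisopropylsilyloxy)chroman-4-one, via mixed anhydride 17 (not isolated)
Conditions: TFAA (2 equiv), CH2Cl2, −30 to 0 °C; quench into cold pH 7 buffer
Reagents that add atoms: none
Why: TFAA converts acid 16 into the mixed anhydride 17, whose acyl carbon, activated further by the trifluoroacetic acid set free, is attacked by C4a of ring A; loss of the C4a proton from the arenium ion completes the C4–C4a bond. The closest known reaction type is the intramolecular Friedel–Crafts acylation of 3-aryloxypropanoic acids to chroman-4-ones through their trifluoroacetic mixed anhydrides. Ring C closes in a 6-exo-trig mode, the arene carbon adding to an acyl C=O that lies outside the forming ring. No stereocentre is created; C3, set in step 5, has only to be retained, which rests on the absence of any base and on a cold closure onto a ring with two oxygen donors that should outrun ketene formation from 17 and enolisation of 18. The regioselectivity needed is C4a over C8, both ortho to O1: C4a is para to the C7 silyloxy group and unhindered, whereas C8 is wedged between O1 and the bulky triisopropylsilyloxy group. Because no free acylium ion is generated by a strong Lewis acid, loss of CO to the oxygen-stabilised benzylic cation is not expected, and the terminal alkene and the aryl silyl ethers should tolerate cold trifluoroacetic acid where a prenyl group would not.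

Step 13
Reactants: 18 (3S)-6-allyl-3-[2,5-dimethoxy-4-(triisopropylsilyloxy)phenyl]-7-(triisopropylsilyloxy)chroman-4-one
Product: 19 (3S)-3-[2,5-dimethoxy-4-(triisopropylsilyloxy)phenyl]-6-(3-methylbut-2-en-1-yl)-7-(triisopropylsilyloxy)chroman-4-one
Conditions: 2-methylbut-2-ene (large excess), RuCl2(H2IMes)(PCy3)(=CHPh) (second-generation Grubbs catalyst, cat.), CH2Cl2, rt to 40 °C
Reagents that add atoms: 2-methylbut-2-ene, CC=C(C)C
Why: Olefin cross-metathesis, in which the terminal allyl alkene exchanges its CH2 terminus for the isopropylidene unit of the excess trisubstituted alkene, giving the prenyl group with no E/Z question, releasing propene and leaving the enolisable C3 alone under neutral conditions.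

Step 14
Reactants: 19 (3S)-3-[2,5-dimethoxy-4-(triisopropylsilyloxy)phenyl]-6-(3-methylbut-2-en-1-yl)-7-(triisopropylsilyloxy)chroman-4-one
Product: 20 (3S)-7-hydroxy-3-(4-hydroxy-2,5-dimethoxyphenyl)-6-(3-methylbut-2-en-1-yl)chroman-4-one (CNP0256988.2)
Conditions: Bu4NF (2.5 equiv), AcOH (3 equiv), THF, 0 °C
Reagents that add atoms: none
Why: Fluoride-induced cleavage of both aryl silyl ethers, with acetic acid protonating each phenoxide as it forms so that no base able to enolise C3 and no acid able to cyclise the ortho-prenyl phenol is present.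

**Compound list**

1 | 4-bromo-2,5-dimethoxybenzaldehyde | COc1cc(C=O)c(OC)cc1Br | starting material
2 | 4-bromo-2,5-dimethoxyphenyl formate | COc1cc(OC=O)c(OC)cc1Br | intermediate (not isolated)
3 | 4-bromo-2,5-dimethoxyphenol | COc1cc(O)c(OC)cc1Br | intermediate
4 | (4-bromo-2,5-dimethoxyphenoxy)triisopropylsilane | COc1cc(O[Si](C(C)C)(C(C)C)C(C)C)c(OC)cc1Br | intermediate
5 | diethyl malonate | CCOC(=O)CC(=O)OCC | starting material
6 | diethyl 2-[2,5-dimethoxy-4-(triisopropylsilyloxy)phenyl]malonate | CCOC(=O)C(C(=O)OCC)c1cc(OC)c(O[Si](C(C)C)(C(C)C)C(C)C)cc1OC | intermediate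
7 | 2-[2,5-dimethoxy-4-(triisopropylsilyloxy)phenyl]propane-1,3-diol | OCC(CO)c1cc(OC)c(O[Si](C(C)C)(C(C)C)C(C)C)cc1OC | intermediate
8 | (2S)-2-[2,5-dimethoxy-4-(triisopropylsilyloxy)phenyl]-3-hydroxypropyl acetate | CC(=O)OC[C@H](CO)c1cc(OC)c(O[Si](C(C)C)(C(C)C)C(C)C)cc1OC | intermediate
9 | 4-bromoresorcinol | Oc1ccc(Br)c(O)c1 | starting material
10 | 1-bromo-2,4-bis(triisopropylsilyloxy)benzene | CC(C)[Si](Oc1ccc(Br)c(O[Si](C(C)C)(C(C)C)C(C)C)c1)(C(C)C)C(C)C | intermediate
11 | 1-allyl-2,4-bis(triisopropylsilyloxy)benzene | C=CCc1ccc(O[Si](C(C)C)(C(C)C)C(C)C)cc1O[Si](C(C)C)(C(C)C)C(C)C | intermediate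
12 | 4-allyl-3-(triisopropylsilyloxy)phenol | C=CCc1ccc(O)cc1O[Si](C(C)C)(C(C)C)C(C)C | intermediate
13 | (2S)-3-[4-allyl-3-(triisopropylsilyloxy)phenoxy]-2-[2,5-dimethoxy-4-(triisopropylsilyloxy)phenyl]propyl acetate | CC(=O)OC[C@H](COc1ccc(CC=C)c(O[Si](C(C)C)(C(C)C)C(C)C)c1)c1cc(OC)c(O[Si](C(C)C)(C(C)C)C(C)C)cc1OC | intermediate
14 | (2R)-3-[4-allyl-3-(triisopropylsilyloxy)phenoxy]-2-[2,5-dimethoxy-4-(triisopropylsilyloxy)phenyl]propan-1-ol | OC[C@H](COc1ccc(CC=C)c(O[Si](C(C)C)(C(C)C)C(C)C)c1)c1cc(OC)c(O[Si](C(C)C)(C(C)C)C(C)C)cc1OC | intermediate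
15 | (2S)-3-[4-allyl-3-(triisopropylsilyloxy)phenoxy]-2-[2,5-dimethoxy-4-(triisopropylsilyloxy)phenyl]propanal | O=C[C@H](COc1ccc(CC=C)c(O[Si](C(C)C)(C(C)C)C(C)C)c1)c1cc(OC)c(O[Si](C(C)C)(C(C)C)C(C)C)cc1OC | intermediate (not isolated)
16 | (2S)-3-[4-allyl-3-(triisopropylsilyloxy)phenoxy]-2-[2,5-dimethoxy-4-(triisopropylsilyloxy)phenyl]propanoic acid | OC(=O)[C@H](COc1ccc(CC=C)c(O[Si](C(C)C)(C(C)C)C(C)C)c1)c1cc(OC)c(O[Si](C(C)C)(C(C)C)C(C)C)cc1OC | intermediate
17 | mixed anhydride of 16 with trifluoroacetic acid, (2S) | O=C(OC(=O)C(F)(F)F)[C@H](COc1ccc(CC=C)c(O[Si](C(C)C)(C(C)C)C(C)C)c1)c1cc(OC)c(O[Si](C(C)C)(C(C)C)C(C)C)cc1OC | intermediate (not isolated)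
18 | (3S)-6-allyl-3-[2,5-dimethoxy-4-(triisopropylsilyloxy)phenyl]-7-(triisopropylsilyloxy)chroman-4-one | COc1cc([C@H]2COc3cc(O[Si](C(C)C)(C(C)C)C(C)C)c(CC=C)cc3C2=O)c(OC)cc1O[Si](C(C)C)(C(C)C)C(C)C | intermediate
19 | (3S)-3-[2,5-dimethoxy-4-(triisopropylsilyloxy)phenyl]-6-(3-methylbut-2-en-1-yl)-7-(triisopropylsilyloxy)chroman-4-one | COc1cc([C@H]2COc3cc(O[Si](C(C)C)(C(C)C)C(C)C)c(CC=C(C)C)cc3C2=O)c(OC)cc1O[Si](C(C)C)(C(C)C)C(C)C | intermediate
20 | (3S)-7-hydroxy-3-(4-hydroxy-2,5-dimethoxyphenyl)-6-(3-methylbut-2-en-1-yl)chroman-4-one | COc1cc([C@H]2COc3cc(O)c(CC=C(C)C)cc3C2=O)c(OC)cc1O | target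

**Step count**

Total steps: 14. Longest linear sequence: 11 steps (steps 1–5 and 9–14); steps 6–8 form the ring A branch.

**Steps most likely to fail**

Step 12 (key step). What may go wrong is erosion of the C3 configuration, either by ketene formation from the mixed anhydride or by acid-catalysed enolisation of the new ketone. The fallback resets the stereocentre after ring closure instead of relying on retention. Setting out from 18 of whatever enantiomeric purity, asymmetric transfer hydrogenation under dynamic kinetic resolution with RuCl[(S,S)-TsDPEN](p-cymene) in HCO2H/Et3N should give (3S,4S)-6-allyl-3-[2,5-dimethoxy-4-(triisopropylsilyloxy)phenyl]-7-(triisopropylsilyloxy)chroman-4-ol F1, the cis alcohol, because Et3N equilibrates C3 of the ketone faster than the ketone is reduced. The (4S) sense is expected by analogy with chroman-4-one. Dess–Martin periodinane with NaHCO3 in CH2Cl2 at 0 °C then reoxidises C4 without base and returns to 18. The same detour would repair any erosion suffered in step 11.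

Step 5. What may go wrong is insufficient or reversed discrimination of the two enantiotopic hydroxymethyl arms, for instance because the ortho methoxy group disturbs binding in the enzyme. The fallback is a non-enzymatic desymmetrisation. Setting out from 7, vinyl benzoate with Et2Zn and a ProPhenol ligand (dinuclear zinc catalyst, both ligand enantiomers available, so the sense can be chosen) should give (2S)-2-[2,5-dimethoxy-4-(triisopropylsilyloxy)phenyl]-3-hydroxypropyl benzoate F2. Mitsunobu coupling with 12 as in step 9 gives (2S)-3-[4-allyl-3-(triisopropylsilyloxy)phenoxy]-2-[2,5-dimethoxy-4-(triisopropylsilyloxy)phenyl]propyl benzoate F3, and (i-Bu)2AlH as in step 10 returns to 14.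

Step 8. What may go wrong is poor discrimination between the two aryl silyl ethers, or over-cleavage to the diol. The fallback gives the two oxygens different silyl groups before the allyl group is installed. Setting out from 9, TBSCl (1.0 equiv) with imidazole in CH2Cl2 at −20 °C should silylate the oxygen para to bromine, the less hindered and more nucleophilic one, to give 2-bromo-5-(tert-butyldimethylsilyloxy)phenol F4. TIPSOTf with 2,6-lutidine caps the oxygen next to bromine to give [4-bromo-3-(triisopropylsilyloxy)phenoxy](tert-butyl)dimethylsilane F5, and Stille allylation as in step 7 gives [4-allyl-3-(triisopropylsilyloxy)phenoxy](tert-butyl)dimethylsilane F6. K2CO3 in MeOH at 0 °C then removes only the unhindered aryl tert-butyldimethylsilyl ether, a discrimination that rests on the nature of the silyl groups as well as on the ortho substituent, and returns to 12.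

**Further compounds**

F1 | step 12 | (3S,4S)-6-allyl-3-[2,5-dimethoxy-4-(triisopropylsilyloxy)phenyl]-7-(triisopropylsilyloxy)chroman-4-ol | COc1cc([C@H]2COc3cc(O[Si](C(C)C)(C(C)C)C(C)C)c(CC=C)cc3[C@H]2O)c(OC)cc1O[Si](C(C)C)(C(C)C)C(C)C
F2 | step 5 | (2S)-2-[2,5-dimethoxy-4-(triisopropylsilyloxy)phenyl]-3-hydroxypropyl benzoate | O=C(OC[C@H](CO)c1cc(OC)c(O[Si](C(C)C)(C(C)C)C(C)C)cc1OC)c1ccccc1
F3 | step 5 | (2S)-3-[4-allyl-3-(triisopropylsilyloxy)phenoxy]-2-[2,5-dimethoxy-4-(triisopropylsilyloxy)phenyl]propyl benzoate | O=C(OC[C@H](COc1ccc(CC=C)c(O[Si](C(C)C)(C(C)C)C(C)C)c1)c1cc(OC)c(O[Si](C(C)C)(C(C)C)C(C)C)cc1OC)c1ccccc1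
F4 | step 8 | 2-bromo-5-(tert-butyldimethylsilyloxy)phenol | CC(C)(C)[Si](C)(C)Oc1ccc(Br)c(O)c1
F5 | step 8 | [4-bromo-3-(triisopropylsilyloxy)phenoxy](tert-butyl)dimethylsilane | CC(C)(C)[Si](C)(C)Oc1ccc(Br)c(O[Si](C(C)C)(C(C)C)C(C)C)c1
F6 | step 8 | [4-allyl-3-(triisopropylsilyloxy)phenoxy](tert-butyl)dimethylsilane | C=CCc1ccc(O[Si](C)(C)C(C)(C)C)cc1O[Si](C(C)C)(C(C)C)C(C)C
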